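## Retrosynthetic overview

1. All thirty carbons and the stereocentre come from two molecules of (2S)-naringenin 1. Rings A, B and C of both halves are bought, and no ring is built de novo.
2. C-3–C-3'' disconnection: silyl enol ether 2 (from 1) is the monomer. Its oxidative dimerisation gives the C2-symmetric trans,trans-3,3''-biflavanone as hexasilyl ether 3 and, after desilylation, hexaphenol 4. C-2 of naringenin dictates C-3.
3. Key disconnection (isomerisation of 4): ring C of one half opens to quinone methide 5. Ring B of the other half adds through its ipso carbon to give the dearomatised spirodienone 6. Fragmentation of 6 gives target 7 (net 1,4-aryl shift, which breaks the symmetry of 4).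
4. Ring events in order: none before the key step. In it, one ring C opens, a transient spiro-cyclopentane forms and breaks, and the other ring C becomes the chromone.

Assumption: commercial (2S)-naringenin (the aglycone of the citrus by-product naringin) is used at ≥98% ee; it is the only source of chirality, and the target centre is (S) by CIP.

## Route

**Step 1**
Reactants: 1 (2S)-naringenin
Product: 2 (2S)-4,5,7-tris(tert-butyldimethylsilyloxy)-2-[4-(tert-butyldimethylsilyloxy)phenyl]-2H-chromene (tetrasilyl enol ether of naringenin)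
Conditions: TBSOTf (4.6 equiv), Et3N (7 equiv), CH2Cl2, −78 °C → 0 °C
Reagents that add atoms: tert-butyldimethylsilyl trifluoromethanesulfonate, CC(C)(C)[Si](C)(C)OS(=O)(=O)C(F)(F)F
Why: Soft enolisation/silylation: the phenols are silylated, then the O-silylated ketone is deprotonated at C-3 by Et3N, so no free enolate forms, retro-oxa-Michael ring opening is avoided and C-2 is untouched (no new stereocentre).

**Step 2**
Reactants: 2 tetrasilyl enol ether (two molecules)
Product: 3 (2S,3R,2''S,3''R)-5,7,4',5'',7'',4'''-hexakis(tert-butyldimethylsilyloxy)-3,3''-biflavanone (trans,trans, C2-symmetric)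
Conditions: (NH4)2Ce(NO3)6 (1.1 equiv per 2), NaHCO3, MeCN/CH2Cl2, −30 °C → 0 °C
Reagents that add atoms: none
Why: Oxidative enol-silane homocoupling (one-electron oxidation by tetravalent cerium, C-3 radical addition to a second enol silane, second oxidation and desilylation to the 1,4-diketone); the C-3–C-3'' bond forms anti to the C-2 aryl group on each half, and since both halves are (2S) the only trans,trans product is the C2-symmetric (3R,3''R) isomer, which is also the thermodynamic (diequatorial) one.

**Step 3**
Reactants: 3 hexasilyl biflavanone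
Product: 4 (2S,3R,2''S,3''R)-5,7,4',5'',7'',4'''-hexahydroxy-3,3''-biflavanone (trans,trans-3,3''-binaringenin, chamaejasmin-type)
Conditions: HF·pyridine, pyridine, THF, 0 °C → 23 °C
Reagents that add atoms: none
Why: Fluoride cleavage of aryl silyl ethers under mildly acidic, base-free conditions, so no enolate or chalcone can form and C-3/C-3'' are not scrambled.

**Step 4**
Reactants: 4 hexahydroxy-3,3''-biflavanone
Product: 7 (+)-chamaechromone, via quinone methide 5 (not isolated), via spirodienone 6 (not isolated)
Conditions: TfOH (10 mol %), HFIP, 0 °C → 23 °C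
Reagents that add atoms: none
Why: Proposed new method: acid ionises the C-2''–O bond of one flavanone half (4'''-hydroxyl push) to the O-protonated quinone methide 5, whose cationic carbon is captured in a 5-exo ipso attack by the para-hydroxyphenyl ring of the other half to give dearomatised spirodienone 6, and 6 rearomatises by retro-Friedel–Crafts cleavage of its C-1'–C-2 bond, the departing C-2 oxocarbenium losing H-3 to become the chromone (an aromatic benzopyrylium when protonated, which drives the isomerisation); no bond at C-3'' is broken, so its configuration is retained (3''R in 4, named S in 7 only because CIP priorities change), and the closest known reaction types are phenol ipso-spirocyclisations onto carbocations, cationic 1,4-aryl migrations through spiro arenium ions and acid-mediated para-quinone-methide Friedel–Crafts alkylations.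

## Compound list

1 | (2S)-naringenin, (2S)-5,7-dihydroxy-2-(4-hydroxyphenyl)chroman-4-one | O=C1C[C@@H](c2ccc(O)cc2)Oc2cc(O)cc(O)c21 | starting material

2 | (2S)-4,5,7-tris(tert-butyldimethylsilyloxy)-2-[4-(tert-butyldimethylsilyloxy)phenyl]-2H-chromene | CC(C)(C)[Si](C)(C)OC1=C[C@@H](c2ccc(O[Si](C)(C)C(C)(C)C)cc2)Oc2cc(O[Si](C)(C)C(C)(C)C)cc(O[Si](C)(C)C(C)(C)C)c21 | intermediate

3 | (2S,3R,2''S,3''R)-5,7,4',5'',7'',4'''-hexakis(tert-butyldimethylsilyloxy)-3,3''-biflavanone | O=C1c2c(O[Si](C)(C)C(C)(C)C)cc(O[Si](C)(C)C(C)(C)C)cc2O[C@H](c2ccc(O[Si](C)(C)C(C)(C)C)cc2)[C@H]1[C@H]1C(=O)c2c(O[Si](C)(C)C(C)(C)C)cc(O[Si](C)(C)C(C)(C)C)cc2O[C@@H]1c1ccc(O[Si](C)(C)C(C)(C)C)cc1 | intermediate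

4 | (2S,3R,2''S,3''R)-5,7,4',5'',7'',4'''-hexahydroxy-3,3''-biflavanone | O=C1c2c(O)cc(O)cc2O[C@H](c2ccc(O)cc2)[C@H]1[C@H]1C(=O)c2c(O)cc(O)cc2O[C@@H]1c1ccc(O)cc1 | intermediate

5 | para-quinone methide from opening ring C of one half of 4 (drawn neutral; O-protonated in the acid medium); the three remaining centres are as in 4 | O=C1C=CC(=C[C@H](C(=O)c2c(O)cc(O)cc2O)[C@H]2C(=O)c3c(O)cc(O)cc3O[C@@H]2c2ccc(O)cc2)C=C1 | intermediate (not isolated)

6 | spiro[cyclohexa-2,5-dien-4-one-1,1'-cyclopentane] trans-fused to the intact chromanone (drawn neutral); the new 4-hydroxyphenyl-bearing centre is drawn trans to the aroyl group and is lost on fragmentation | O=C1C=CC2(C=C1)[C@@H](c1ccc(O)cc1)[C@H](C(=O)c1c(O)cc(O)cc1O)[C@H]1C(=O)c3c(O)cc(O)cc3O[C@H]21 | intermediate (not isolated)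

7 | (+)-chamaechromone, (S)-3-[1,1-bis(4-hydroxyphenyl)-3-oxo-3-(2,4,6-trihydroxyphenyl)propan-2-yl]-5,7-dihydroxychromen-4-one | O=C(c1c(O)cc(O)cc1O)[C@H](c1coc2cc(O)cc(O)c2c1=O)C(c1ccc(O)cc1)c1ccc(O)cc1 | target

## Step count and risk

Total step count: 4. Longest linear sequence: 4.

Steps most likely to fail:

**Step 4 (1,4-aryl shift).** The cation of 5 may lose H-3'' to give the chalcone, which erodes ee, or may simply re-close without migration. Fallback (desymmetrise first and keep the phenols silylated), setting out from 3 and coming back at 7: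
- One ketone of 3 is converted with one equivalent of TBSOTf/Et3N (CH2Cl2, −20 °C) into the mono silyl enol ether of hexasilyl biflavanone F3; recovered 3 is recycled.
- A catalytic silyl Lewis acid (TMSOTf, CH2Cl2/HFIP, −40 °C) then ionises the remaining flavanone half. Its cation is captured ipso by the silyloxyphenyl ring of the enol-silane half. That aryl group now leaves from a 4-silyloxy-2H-chromene, so an aromatic 4-silyloxybenzopyrylium ion forms directly and gives the chromone on aqueous work-up.
- The product, hexakis-O-TBS chamaechromone F4, is desilylated with HF·pyridine to 7.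

**Step 2 (oxidative dimerisation).** Over-oxidation to the flavone, α-nitrate formation or steric failure of the hindered C-3–C-3'' coupling are possible. Fallback (redox-neutral radical/enol-silane cross-coupling in place of the two-fold oxidation), setting out from 2 and coming back at 3:
- Half of 2 is brominated (NBS, THF, −78 °C) to trans-(2R,3R)-3-bromo-5,7-bis(tert-butyldimethylsilyloxy)-2-[4-(tert-butyldimethylsilyloxy)phenyl]chroman-4-one F2.
- Visible-light photoredox catalysis (Ir(ppy)3, 2,6-lutidine, MeCN/CH2Cl2, blue LED) reduces F2 to the C-3 radical, which adds anti to the aryl group of a second molecule of 2.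
- The resulting α-silyloxy radical is oxidised by the catalyst and desilylated to give 3.

**Step 1 (persilylation/enol silane).** The adjacent 4- and 5-silyloxy groups are crowded, and C-2 could erode if a free phenoxide or enolate opens the ring. Fallback (no enol silane at all), setting out from 1 and coming back at 3 without passing through 2:
- Only the phenols are protected (TBSOTf 3.3 equiv, 2,6-lutidine, CH2Cl2, −78 °C) to give (2S)-5,7,4'-tris-O-TBS-naringenin F1.
- Its lithium enolate (LDA, THF, −78 °C) is dimerised directly by oxidative enolate coupling with CuCl2 (DMF/THF, −78 → −40 °C). The same anti-to-aryl control gives 3.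

## Further compounds

F1 | step 1 | (2S)-5,7-bis(tert-butyldimethylsilyloxy)-2-[4-(tert-butyldimethylsilyloxy)phenyl]chroman-4-one | O=C1C[C@@H](c2ccc(O[Si](C)(C)C(C)(C)C)cc2)Oc2cc(O[Si](C)(C)C(C)(C)C)cc(O[Si](C)(C)C(C)(C)C)c21

F2 | step 2 | trans-(2R,3R)-3-bromo-5,7-bis(tert-butyldimethylsilyloxy)-2-[4-(tert-butyldimethylsilyloxy)phenyl]chroman-4-one | O=C1c2c(O[Si](C)(C)C(C)(C)C)cc(O[Si](C)(C)C(C)(C)C)cc2O[C@H](c2ccc(O[Si](C)(C)C(C)(C)C)cc2)[C@H]1Br

F3 | step 4 | mono(tert-butyldimethylsilyl) enol ether of 3 (one half as 4-silyloxy-2H-chromene, the three remaining centres as in 3) | O=C1c2c(O[Si](C)(C)C(C)(C)C)cc(O[Si](C)(C)C(C)(C)C)cc2O[C@H](c2ccc(O[Si](C)(C)C(C)(C)C)cc2)[C@H]1C1=C(O[Si](C)(C)C(C)(C)C)c2c(O[Si](C)(C)C(C)(C)C)cc(O[Si](C)(C)C(C)(C)C)cc2O[C@@H]1c1ccc(O[Si](C)(C)C(C)(C)C)cc1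

F4 | step 4 | hexakis-O-(tert-butyldimethylsilyl)chamaechromone (one hydroxyl ortho to the ketone free) | O=C(c1c(O)cc(O[Si](C)(C)C(C)(C)C)cc1O[Si](C)(C)C(C)(C)C)[C@H](c1coc2cc(O[Si](C)(C)C(C)(C)C)cc(O[Si](C)(C)C(C)(C)C)c2c1=O)C(c1ccc(O[Si](C)(C)C(C)(C)C)cc1)c1ccc(O[Si](C)(C)C(C)(C)C)cc1
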